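The quinone ring (ring B: C1, C2, C3, C4, C4a, C8a) is opened between C2 and C3. C3 is the α-carbon of an aryl ketone at C4 that already carries the (S)-2-hydroxypropyl chain; C2 is the ester carbon of an arylacetate on C8a. The key step exploits the 1,3-dioxygenation C2–OH/C4=O flanking C3: a Dieckmann-type Claisen closure forms C2–C3 and gives a naphthalene-1,3-diol whose autoxidation in the same flask installs C1=O, so the complete 2-hydroxy-1,4-naphthoquinone arises in one operation. The precursor is an ethyl 2-(2-acylaryl)acetate, assembled from 1-bromo-2,4,5-trimethoxybenzene, whose bromine first directs lithiation (lactone opening with (S)-γ-valerolactone) and then serves as cross-coupling handle.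

Key step: step 3

Remark on numbering: naphthalene-1,4-dione numbering of the target is used throughout (C1=O, C2–OH, C3–side chain, C4=O, OMe at C5, C6 and C8); the side-chain stereocentre is (S).

Assumption: (S)-γ-valerolactone, LiN(i-Pr)2 solution and BrZnCH2CO2Et solution are taken as commercial; the stereocentre of the lactone is the carbinol carbon, so it is carried unchanged into the target.

Step 1
Reactants: 1 1-bromo-2,4,5-trimethoxybenzene; 2 (S)-γ-valerolactone
Product: 4 (4S)-1-(2-bromo-3,5,6-trimethoxyphenyl)-4-hydroxypentan-1-one, via aryllithium 3 (not isolated)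
Conditions: LiN(i-Pr)2 (LDA, 1.1 equiv), THF, −78 °C, 1 h; then 2 (1.2 equiv), −78 °C, 2 h; aq. NH4Cl at −78 °C
Reagents that add atoms: none
Why: Directed ortho-lithiation followed by acyl substitution on a lactone: the amide base should remove the proton flanked by bromine and methoxy (far more acidic toward LiN(i-Pr)2 than the proton between two methoxy groups), and the hindered aryllithium should open the lactone to a lithium lactolate that resists a second addition, while the (S)-carbinol centre of 2 is not involved and is retained.

Step 2
Reactants: 4 (4S)-1-(2-bromo-3,5,6-trimethoxyphenyl)-4-hydroxypentan-1-one; 5 (2-ethoxy-2-oxoethyl)zinc bromide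
Product: 6 ethyl 2-{2-[(4S)-4-hydroxypentanoyl]-3,4,6-trimethoxyphenyl}acetate
Conditions: 5 (3 equiv), Pd2(dba)3 (2.5 mol %), XPhos (10 mol %), THF, 50 °C; aq. NH4Cl
Reagents that add atoms: none
Why: Negishi-type α-arylation with a Reformatsky zinc enolate: the neutral zinc enolate does not enolise the ketone and should add only slowly to this carbonyl, which is flanked by two ortho substituents and partly masked as the zinc lactolate once one equivalent of 5 has been consumed by the free hydroxyl, while the bulky biarylphosphine on zerovalent palladium should permit oxidative addition and reductive elimination at the doubly ortho-substituted bromide.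

Step 3
Reactants: 6 ethyl 2-{2-[(4S)-4-hydroxypentanoyl]-3,4,6-trimethoxyphenyl}acetate
Product: 8 2-hydroxy-3-[(2S)-2-hydroxypropyl]-5,6,8-trimethoxynaphthalene-1,4-dione, via naphthalene-1,3-diol 7 (not isolated)
Conditions: NaOEt (4 equiv), EtOH, argon, 0 → 50 °C; then O2 (1 atm), rt; dilute HCl to pH 3–4 at 0 °C
Reagents that add atoms: dioxygen, O=O
Why: Ethoxide reversibly enolises the aryl ketone at its only α-carbon (future C3), and this enolate attacks the neutral ester carbonyl (future C2) in a Dieckmann-type Claisen condensation that expels ethoxide and, after enolisation, gives the aromatic naphthalene-1,3-diolate of 7. Ring B is closed in the 6-(enolendo)-exo-trig mode. When O2 is admitted, the electron-rich naphtholate is autoxidised at its free C1–H position (hydroperoxide, then loss of water), which installs the C1 carbonyl and leaves the hydroxyquinone as its acidic, oxidation-resistant enolate until acidification. The closest known reaction type is the alkoxide-mediated Claisen cyclisation and aerobic oxidation of 2-acylarylacetates to 3-substituted 2-hydroxy-1,4-naphthoquinones. No stereocentre is formed, and the (S)-carbinol, which carries no acidic hydrogen and sits γ to the ketone, cannot epimerise or undergo retro-aldol cleavage. The step needs C-acylation at C3 through the six-membered ring: the ketone has a single enolisable side, the more acidic benzylic ester enolate has no ring of workable size to close and simply re-equilibrates, any lactone or cyclic hemiketal formed by the side-chain alkoxide is reopened by ethoxide, and aromatisation followed by oxidation makes the productive closure irreversible.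

Step 4
Reactants: 8 2-hydroxy-3-[(2S)-2-hydroxypropyl]-5,6,8-trimethoxynaphthalene-1,4-dione
Product: 10 2-hydroxy-3-[(2S)-2-acetoxypropyl]-5,6,8-trimethoxynaphthalene-1,4-dione, via bis-acetate 9 (not isolated)
Conditions: Ac2O (4 equiv), pyridine, DMAP (cat.), CH2Cl2, 0 °C → rt; then MeOH, Et3N, 0 °C → rt; dilute aq. citric acid work-up
Reagents that add atoms: acetic anhydride, CC(=O)OC(C)=O
Why: Exhaustive DMAP-catalysed O-acetylation followed by chemoselective methanolysis: the quinone enol acetate is a vinylogous mixed anhydride and should be cleaved by MeOH/Et3N far faster than the secondary alkyl acetate, and acylation at oxygen leaves the (S)-centre untouched (retention).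

Compound list
1 | 1-bromo-2,4,5-trimethoxybenzene | COc1cc(OC)c(OC)cc1Br | starting material
2 | (S)-γ-valerolactone, (5S)-5-methyloxolan-2-one | C[C@H]1CCC(=O)O1 | starting material
3 | (2-bromo-3,5,6-trimethoxyphenyl)lithium (aryllithium, formed in the flask) | [Li]c1c(Br)c(OC)cc(OC)c1OC | intermediate
4 | (4S)-1-(2-bromo-3,5,6-trimethoxyphenyl)-4-hydroxypentan-1-one | C[C@H](O)CCC(=O)c1c(Br)c(OC)cc(OC)c1OC | intermediate
5 | (2-ethoxy-2-oxoethyl)zinc bromide | CCOC(=O)C[Zn]Br | starting material
6 | ethyl 2-{2-[(4S)-4-hydroxypentanoyl]-3,4,6-trimethoxyphenyl}acetate | C[C@H](O)CCC(=O)c1c(CC(=O)OCC)c(OC)cc(OC)c1OC | intermediate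
7 | 2-[(2S)-2-hydroxypropyl]-5,7,8-trimethoxynaphthalene-1,3-diol (formed in the flask) | C[C@H](O)Cc1c(O)cc2c(OC)cc(OC)c(OC)c2c1O | intermediate
8 | 2-hydroxy-3-[(2S)-2-hydroxypropyl]-5,6,8-trimethoxynaphthalene-1,4-dione | C[C@H](O)CC1=C(O)C(=O)c2c(OC)cc(OC)c(OC)c2C1=O | intermediate
9 | 2-acetoxy-3-[(2S)-2-acetoxypropyl]-5,6,8-trimethoxynaphthalene-1,4-dione (bis-acetate, formed in the flask) | C[C@H](OC(C)=O)CC1=C(OC(C)=O)C(=O)c2c(OC)cc(OC)c(OC)c2C1=O | intermediate
10 | 2-hydroxy-3-[(2S)-2-acetoxypropyl]-5,6,8-trimethoxynaphthalene-1,4-dione (CNP0321270.1) | COc1cc(OC)c2c(c1OC)C(=O)C(C[C@H](C)OC(C)=O)=C(O)C2=O | target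

Total step count: 4. Longest linear sequence: 4 steps (1 → 4 → 6 → 8 → 10).

The three steps most likely to fail are step 1, step 2 and step 3, in this order of risk.

At step 1, proton transfer from the lactone α-position to the aryllithium, relayed by the diisopropylamine in the flask, may outrun acyl substitution, and the ortho-bromo aryllithium may lose LiBr to an aryne while the slow acylation proceeds. The fallback sets out from 1 and separates metalation from acylation. Lithiation with LiN(i-Pr)2 at −78 °C and an immediate iodine quench should give 1-bromo-2-iodo-3,4,6-trimethoxybenzene F1, which is isolated free of amine. Selective iodine–magnesium exchange with i-PrMgCl·LiCl (THF, −20 °C) should give (2-bromo-3,5,6-trimethoxyphenyl)magnesium chloride F2, a far less basic nucleophile that should not eliminate magnesium halide at this temperature. Its addition to lactone 2 (LaCl3·2LiCl as additive if needed) and NH4Cl work-up comes back to the route at 4.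

At step 2, transmetalation and reductive elimination at the doubly ortho-substituted arylpalladium may be slow, so that protodebromination, Reformatsky addition of the zinc enolate to the ketone and quenching of the enolate by the free hydroxyl take over. The fallback sets out from 4 and uses a copper-catalysed, carbonyl-assisted arylation of a soft carbon acid instead. Diethyl malonate, CuI, 2-picolinic acid and Cs2CO3 in dioxane at 70 °C, conditions under which the ortho ketone assists rather than hinders, should give diethyl 2-{2-[(4S)-4-hydroxypentanoyl]-3,4,6-trimethoxyphenyl}propanedioate F3. Krapcho dealkoxycarbonylation (LiCl, H2O, DMSO, 140 °C) then comes back to the route at 6.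

At step 3, autoxidation of the very electron-rich naphtholate may run on to oxidative coupling, to oxygenation at the alkyl-bearing C3 or to ring degradation, and the free side-chain alkoxide may tie up the ketone as a cyclic hemiketal and retard enolisation and closure. The fallback sets out from 6, masks the alcohol and separates closure from oxidation. Silylation (TBSCl, imidazole, DMF) should give ethyl 2-{2-[(4S)-4-(tert-butyldimethylsilyloxy)pentanoyl]-3,4,6-trimethoxyphenyl}acetate F4. The same C2–C3 Claisen closure under strictly anaerobic conditions (KOt-Bu, t-BuOH/THF, argon, degassed dilute HCl quench) should give isolated 2-[(2S)-2-(tert-butyldimethylsilyloxy)propyl]-5,7,8-trimethoxynaphthalene-1,3-diol F5. A discrete catalytic oxidation (O2, Co(salen), DMF, rt) should give 2-hydroxy-3-[(2S)-2-(tert-butyldimethylsilyloxy)propyl]-5,6,8-trimethoxynaphthalene-1,4-dione F6, and desilylation with HF·pyridine in MeCN comes back to the route at 8.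

Further compounds
F1 | step 1 | 1-bromo-2-iodo-3,4,6-trimethoxybenzene | COc1cc(OC)c(OC)c(I)c1Br
F2 | step 1 | (2-bromo-3,5,6-trimethoxyphenyl)magnesium chloride | COc1cc(OC)c(OC)c([Mg]Cl)c1Br
F3 | step 2 | diethyl 2-{2-[(4S)-4-hydroxypentanoyl]-3,4,6-trimethoxyphenyl}propanedioate | C[C@H](O)CCC(=O)c1c(C(C(=O)OCC)C(=O)OCC)c(OC)cc(OC)c1OC
F4 | step 3 | ethyl 2-{2-[(4S)-4-(tert-butyldimethylsilyloxy)pentanoyl]-3,4,6-trimethoxyphenyl}acetate | C[C@H](O[Si](C)(C)C(C)(C)C)CCC(=O)c1c(CC(=O)OCC)c(OC)cc(OC)c1OC
F5 | step 3 | 2-[(2S)-2-(tert-butyldimethylsilyloxy)propyl]-5,7,8-trimethoxynaphthalene-1,3-diol | C[C@H](O[Si](C)(C)C(C)(C)C)Cc1c(O)cc2c(OC)cc(OC)c(OC)c2c1O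
F6 | step 3 | 2-hydroxy-3-[(2S)-2-(tert-butyldimethylsilyloxy)propyl]-5,6,8-trimethoxynaphthalene-1,4-dione | C[C@H](O[Si](C)(C)C(C)(C)C)CC1=C(O)C(=O)c2c(OC)cc(OC)c(OC)c2C1=O
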